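**Plan** (side-chain carbons are numbered 1′–13′ from the carbon on C5 of the furanone)

- Retrosynthesis, in order: the O–CH3 bond of a methyl tetronate (protection); the C8′–C9′ σ-bond of the 7′E,9′E-diene together with the C10′–CH3 bond (vinyl iodide 22 + terminal alkyne 7 + AlMe3); furanone C3–C4 (Dieckmann) and C1′–C2′ (alkenyl metal + glycidate); the C2′=C3′ and C7′=C8′ olefin bonds; on the other side the lactam N–C bonds and C3=C4 of the pyrrolinone.
- Enabling feature: C9′H=C10′(CH3)–C11′H2 is a 2-methylalk-1-enyl end with CH3 cis to the new bond, which is what syn CH3–Al addition to the terminal alkyne HC≡C–(CH2)3– on C4 of the pyrrolinone delivers. That ring is a tertiary, N–H-free lactam with a fully substituted β-carbon and should tolerate AlMe3.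
- Forward: the pyrrolinone ring is closed first on a heptynal chain (steps 1–3); the furanone ring is closed on a citronellene-derived chain (steps 4–12); the chain is joined at the diene (step 13); the tetronic acid is unmasked (step 14).
- Stereochemistry: C5 (S) from methyl (S)-glycidate; C6′ (S) from (S)-β-citronellene; 2′Z from the iodo-ylide Wittig reaction; 7′E from Takai–Utimoto silyl-olefination and ipso-iodination with retention; 9′E from syn-carboalumination; the cross-coupling keeps both geometries.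

Key step: step 13

Remark: the lactol carbon of 4, the ozonide carbon of 9 and C2 of diol 12 are uncontrolled centers that are destroyed in the same or the next step.

**Step 1**
Reactants: 1 hept-6-yn-1-ol
Product: 2 hept-6-ynal
Conditions: TEMPO (10 mol%), PhI(OAc)2 (1.1 equiv), CH2Cl2, rt
Reagents that add atoms: none
Why: TEMPO/PhI(OAc)2 (oxoammonium) oxidation should stop at the aldehyde and leave the terminal alkyne untouched.

**Step 2**
Reactants: 2 hept-6-ynal; 3 glyoxylic acid monohydrate
Product: 4 5-hydroxy-4-(pent-4-yn-1-yl)furan-2(5H)-one (racemic lactol)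
Conditions: morpholine·HCl (1.0 equiv), dioxane/H2O, rt then reflux
Reagents that add atoms: glyoxylic acid monohydrate OC(O)C(=O)O
Why: Morpholinium-mediated aldol-type condensation of the aldehyde α-CH2 with glyoxylic acid and dehydration should give the (Z)-4-oxobut-2-enoic acid, which closes to the γ-hydroxybutenolide carrying the chain at C4.

**Step 3**
Reactants: 4 5-hydroxy-4-(pent-4-yn-1-yl)furan-2(5H)-one; 5 3-methylbutan-1-amine
Product: 7 1-(3-methylbutyl)-4-(pent-4-yn-1-yl)-1,5-dihydro-2H-pyrrol-2-one, via (2Z)-3-{[(3-methylbutyl)amino]methyl}oct-2-en-7-ynoic acid 6 (not isolated)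
Conditions: 5 (1.1 equiv), AcOH, CHCl3, rt; NaBH(OAc)3 (1.5 equiv), rt then 60 °C
Reagents that add atoms: 3-methylbutan-1-amine CC(C)CCN
Why: Direct reductive amination of the ring-chain (aldehyde) tautomer of a γ-hydroxybutenolide, a reaction type known for mucochloric acid, should give the (Z)-γ-amino acid 6, whose cis geometry lets it lactamise (5-exo-trig) to the 4-substituted pyrrolinone.

**Step 4**
Reactants: 8 (S)-β-citronellene
Product: 10 (4S)-4-methylhex-5-enal, via 3,3-dimethyl-5-[(3S)-3-methylpent-4-en-1-yl]-1,2,4-trioxolane 9 (not isolated)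
Conditions: O3 (1.0 equiv, Sudan Red 7B end point), CH2Cl2, −78 °C; Me2S, −78 °C → rt
Reagents that add atoms: ozone [O-][O+]=O
Why: Criegee ozonolysis with one equivalent of ozone should cleave the electron-rich trisubstituted alkene in preference to the monosubstituted vinyl group, and Me2S reduction of ozonide 9 gives the aldehyde without touching the stereocenter.

**Step 5**
Reactants: 10 (4S)-4-methylhex-5-enal
Product: 11 (2Z,6S)-2-iodo-6-methylocta-2,7-diene
Conditions: EtPPh3I, n-BuLi, THF, rt; I2, −78 °C; NaHMDS, −20 °C; 10, −78 °C → rt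
Reagents that add atoms: ethyltriphenylphosphonium iodide CC[P+](c1ccccc1)(c1ccccc1)c1ccccc1.[I-]; iodine II
Why: Stork–Zhao-type Wittig olefination with the α-iodo ylide Ph3P=C(I)CH3 runs under kinetic control through the cis-oxaphosphetane that places the aldehyde chain cis to iodine, which should give the (Z)-2-iodoalk-2-ene.

**Step 6**
Reactants: 11 (2Z,6S)-2-iodo-6-methylocta-2,7-diene
Product: 13 (2S,5Z)-6-iodo-2-methylhept-5-enal, via (3S,6Z)-7-iodo-3-methyloct-6-ene-1,2-diol 12 (not isolated)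
Conditions: OsO4 (2 mol%), NaIO4 (4 equiv), 2,6-lutidine (2 equiv), dioxane/H2O 3:1, rt
Reagents that add atoms: osmium tetroxide (catalytic oxygen carrier) O=[Os](=O)(=O)=O; sodium periodate (stoichiometric oxidant) [Na+].[O-]I(=O)(=O)=O
Why: Lemieux–Johnson cleavage, in which OsO4 should dihydroxylate the unhindered monosubstituted alkene much faster than the electron-poor, hindered iodoalkene, periodate cleaves diol 12, and the lutidine buffer should keep the α-stereocenter from epimerising.

**Step 7**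
Reactants: 13 (2S,5Z)-6-iodo-2-methylhept-5-enal
Product: 14 [(1E,3S,6Z)-7-iodo-3-methylocta-1,6-dien-1-yl]trimethylsilane
Conditions: Me3SiCHBr2 (2 equiv), CrCl2 (8 equiv), THF, rt
Reagents that add atoms: (dibromomethyl)trimethylsilane C[Si](C)(C)C(Br)Br
Why: Takai–Utimoto olefination, in which the gem-dichromium reagent adds to the aldehyde and eliminates to the (E)-alkenylsilane under non-basic conditions that should neither epimerise the α-methyl center nor touch the alkenyl iodide (no nickel present).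

**Step 8**
Reactants: 14 [(1E,3S,6Z)-7-iodo-3-methylocta-1,6-dien-1-yl]trimethylsilane; 15 methyl (2S)-oxirane-2-carboxylate
Product: 18 methyl (2S,4Z,8S,9E)-2-hydroxy-4,8-dimethyl-10-(trimethylsilyl)deca-4,9-dienoate, via [(2E,6S,7E)-6-methyl-8-(trimethylsilyl)octa-2,7-dien-2-yl]lithium 16 (not isolated), via bromo[(2Z,6S,7E)-6-methyl-8-(trimethylsilyl)octa-2,7-dien-2-yl]magnesium 17 (not isolated)
Conditions: t-BuLi (2.05 equiv), Et2O, −78 °C; MgBr2·OEt2 (1.1 equiv), −78 → −40 °C; CuI (10 mol%), 15 (1.5 equiv), THF, −40 → −20 °C; aq NH4Cl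
Reagents that add atoms: methyl (2S)-oxirane-2-carboxylate COC(=O)[C@@H]1CO1
Why: Iodine–lithium exchange proceeds with retention of alkene geometry, and the derived Grignard reagent under copper catalysis should open the glycidic ester by SN2 attack at the unsubstituted C3 (as known for isopropenylmagnesium bromide), so the C2 stereocenter of 15 is carried unchanged into 18 as (S).

**Step 9**
Reactants: 18 methyl (2S,4Z,8S,9E)-2-hydroxy-4,8-dimethyl-10-(trimethylsilyl)deca-4,9-dienoate
Product: 19 methyl (2S,4Z,8S,9E)-4,8-dimethyl-2-(propanoyloxy)-10-(trimethylsilyl)deca-4,9-dienoate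
Conditions: (EtCO)2O (1.5 equiv), Et3N, DMAP (cat.), CH2Cl2, 0 °C → rt
Reagents that add atoms: propanoic anhydride CCC(=O)OC(=O)CC
Why: DMAP-catalysed acylation of the secondary alcohol, in which no stereocenter takes part.

**Step 10**
Reactants: 19 methyl (2S,4Z,8S,9E)-4,8-dimethyl-2-(propanoyloxy)-10-(trimethylsilyl)deca-4,9-dienoate
Product: 20 (5S)-5-[(2Z,6S,7E)-2,6-dimethyl-8-(trimethylsilyl)octa-2,7-dien-1-yl]-4-hydroxy-3-methylfuran-2(5H)-one
Conditions: LiHMDS (2.5 equiv), THF, −78 → 0 °C; 1 M HCl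
Reagents that add atoms: none
Why: Dieckmann condensation, in which the propanoate enolate attacks the neighbouring methyl ester (5-exo-trig), methoxide leaves and the product is protected as its lithium tetronate, so C5, which is deprotonated more slowly than the unhindered propanoate CH2 and is non-acidic in the tetronate, should keep its (S) configuration.

**Step 11**
Reactants: 20 (5S)-5-[(2Z,6S,7E)-2,6-dimethyl-8-(trimethylsilyl)octa-2,7-dien-1-yl]-4-hydroxy-3-methylfuran-2(5H)-one
Product: 21 (5S)-5-[(2Z,6S,7E)-2,6-dimethyl-8-(trimethylsilyl)octa-2,7-dien-1-yl]-4-methoxy-3-methylfuran-2(5H)-one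
Conditions: MeOH, PPh3, DIAD, THF, 0 °C → rt
Reagents that add atoms: methanol CO
Why: Mitsunobu alkylation of the acidic tetronic acid (pKa about 4) with methanol, a reaction known to alkylate O4 regioselectively, should give the base- and organometal-stable methyl tetronate without touching C5.

**Step 12**
Reactants: 21 (5S)-5-[(2Z,6S,7E)-2,6-dimethyl-8-(trimethylsilyl)octa-2,7-dien-1-yl]-4-methoxy-3-methylfuran-2(5H)-one
Product: 22 (5S)-5-[(2Z,6S,7E)-8-iodo-2,6-dimethylocta-2,7-dien-1-yl]-4-methoxy-3-methylfuran-2(5H)-one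
Conditions: NIS (1.3 equiv), (CF3)2CHOH, 0 °C
Reagents that add atoms: N-iodosuccinimide O=C1CCC(=O)N1I
Why: Electrophilic ipso-iododesilylation, in which iodonium attack at the silicon-bearing carbon is driven by β-silyl stabilisation and in HFIP should proceed with retention to the (E)-alkenyl iodide, faster than any reaction at the trisubstituted alkene or the push-pull tetronate alkene.

**Step 13**
Reactants: 7 1-(3-methylbutyl)-4-(pent-4-yn-1-yl)-1,5-dihydro-2H-pyrrol-2-one; 22 (5S)-5-[(2Z,6S,7E)-8-iodo-2,6-dimethylocta-2,7-dien-1-yl]-4-methoxy-3-methylfuran-2(5H)-one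
Product: 25 (5S)-4-methoxy-3-methyl-5-{(2Z,6S,7E,9E)-2,6,10-trimethyl-13-[1-(3-methylbutyl)-5-oxo-2,5-dihydro-1H-pyrrol-3-yl]trideca-2,7,9-trien-1-yl}furan-2(5H)-one, via dimethyl{(1E)-2-methyl-5-[1-(3-methylbutyl)-5-oxo-2,5-dihydro-1H-pyrrol-3-yl]pent-1-en-1-yl}aluminium 23 (not isolated), via chloro{(1E)-2-methyl-5-[1-(3-methylbutyl)-5-oxo-2,5-dihydro-1H-pyrrol-3-yl]pent-1-en-1-yl}zinc 24 (not isolated)
Conditions: 7 (1.25 equiv), AlMe3 (3 equiv), Cp2ZrCl2 (0.5 equiv), CH2Cl2, 0 °C → rt; volatiles removed in vacuo; THF, ZnCl2 (1.2 equiv); 22 (1.0 equiv), Pd(PPh3)4 (5 mol%), rt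
Reagents that add atoms: trimethylaluminium C[Al](C)C
Why: Cp2ZrCl2/AlMe3 should add CH3–Al syn across the terminal alkyne of 7 (methyl to the internal carbon, metal to the terminal CH) to give only the (E)-2-methylalkenyl metal 23; Al→Zn exchange then feeds a Pd(0)/Pd(II) cycle in which oxidative addition into the C–I bond of 22, transmetalation and reductive elimination all go with retention at both alkene carbons, so the new C(sp2)–C(sp2) bond arrives inside a 7′E,9′E-diene. The closest known reaction type is the Negishi one-pot zirconium-catalysed carboalumination/palladium-catalysed alkenyl–alkenyl cross-coupling. No ring is closed and no stereocenter is formed; C5 and C6′ lie away from every reacting atom and carry no hydrogen acidic enough to be removed. The step needs regio- and syn-selectivity in the carbometalation, which the terminal alkyne secures, and chemoselectivity toward the lactam of 7, which has no N–H, has a fully substituted β-carbon and is held as its AlMe3 adduct by the extra reagent. Excess AlMe3 is pumped off before palladium is added so that methyl transfer to 22 does not compete, and the methyl tetronate of 22 offers no acidic or electrophilic site to an alkenylzinc at room temperature.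

**Step 14**
Reactants: 25 (5S)-4-methoxy-3-methyl-5-{(2Z,6S,7E,9E)-2,6,10-trimethyl-13-[1-(3-methylbutyl)-5-oxo-2,5-dihydro-1H-pyrrol-3-yl]trideca-2,7,9-trien-1-yl}furan-2(5H)-one
Product: 26 target
Conditions: NaSEt (5 equiv), DMF, 50 °C; 1 M HCl to pH 3
Reagents that add atoms: none
Why: SN2 O-demethylation of the vinylogous methyl ester by thiolate with the tetronate as leaving group, as used for 4-methoxy-3-methylfuranones, should free the tetronic acid without touching the stereocenters, the diene or the β,β-disubstituted lactam.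

**Compound list**

1 | hept-6-yn-1-ol | C#CCCCCCO | starting material
2 | hept-6-ynal | C#CCCCCC=O | intermediate
3 | glyoxylic acid monohydrate (2,2-dihydroxyacetic acid) | OC(O)C(=O)O | starting material
4 | 5-hydroxy-4-(pent-4-yn-1-yl)furan-2(5H)-one (racemic lactol) | O=C1C=C(CCCC#C)C(O)O1 | intermediate
5 | 3-methylbutan-1-amine | CC(C)CCN | starting material
6 | (2Z)-3-{[(3-methylbutyl)amino]methyl}oct-2-en-7-ynoic acid | OC(=O)/C=C(/CCCC#C)CNCCC(C)C | intermediate (not isolated)
7 | 1-(3-methylbutyl)-4-(pent-4-yn-1-yl)-1,5-dihydro-2H-pyrrol-2-one | O=C1C=C(CCCC#C)CN1CCC(C)C | intermediate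
8 | (S)-β-citronellene, (3S)-3,7-dimethylocta-1,6-diene | C=C[C@@H](C)CCC=C(C)C | starting material
9 | 3,3-dimethyl-5-[(3S)-3-methylpent-4-en-1-yl]-1,2,4-trioxolane (epimers at C5) | CC1(C)OOC(CC[C@H](C)C=C)O1 | intermediate (not isolated)
10 | (4S)-4-methylhex-5-enal | C=C[C@@H](C)CCC=O | intermediate
11 | (2Z,6S)-2-iodo-6-methylocta-2,7-diene | C=C[C@@H](C)CC/C=C(/C)I | intermediate
12 | (3S,6Z)-7-iodo-3-methyloct-6-ene-1,2-diol (epimers at C2) | OCC(O)[C@@H](C)CC/C=C(/C)I | intermediate (not isolated)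
13 | (2S,5Z)-6-iodo-2-methylhept-5-enal | O=C[C@@H](C)CC/C=C(/C)I | intermediate
14 | [(1E,3S,6Z)-7-iodo-3-methylocta-1,6-dien-1-yl]trimethylsilane | C[Si](C)(C)/C=C/[C@@H](C)CC/C=C(/C)I | intermediate
15 | methyl (2S)-oxirane-2-carboxylate (methyl (S)-glycidate) | COC(=O)[C@@H]1CO1 | starting material
16 | [(2E,6S,7E)-6-methyl-8-(trimethylsilyl)octa-2,7-dien-2-yl]lithium (Li cis to the chain) | [Li]/C(C)=C\CC[C@H](C)/C=C/[Si](C)(C)C | intermediate (not isolated)
17 | bromo[(2Z,6S,7E)-6-methyl-8-(trimethylsilyl)octa-2,7-dien-2-yl]magnesium | Br[Mg]/C(C)=C\CC[C@H](C)/C=C/[Si](C)(C)C | intermediate (not isolated)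
18 | methyl (2S,4Z,8S,9E)-2-hydroxy-4,8-dimethyl-10-(trimethylsilyl)deca-4,9-dienoate | COC(=O)[C@@H](O)C/C(C)=C\CC[C@H](C)/C=C/[Si](C)(C)C | intermediate
19 | methyl (2S,4Z,8S,9E)-4,8-dimethyl-2-(propanoyloxy)-10-(trimethylsilyl)deca-4,9-dienoate | COC(=O)[C@@H](OC(=O)CC)C/C(C)=C\CC[C@H](C)/C=C/[Si](C)(C)C | intermediate
20 | (5S)-5-[(2Z,6S,7E)-2,6-dimethyl-8-(trimethylsilyl)octa-2,7-dien-1-yl]-4-hydroxy-3-methylfuran-2(5H)-one | CC1=C(O)[C@H](C/C(C)=C\CC[C@H](C)/C=C/[Si](C)(C)C)OC1=O | intermediate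
21 | (5S)-5-[(2Z,6S,7E)-2,6-dimethyl-8-(trimethylsilyl)octa-2,7-dien-1-yl]-4-methoxy-3-methylfuran-2(5H)-one | CC1=C(OC)[C@H](C/C(C)=C\CC[C@H](C)/C=C/[Si](C)(C)C)OC1=O | intermediate
22 | (5S)-5-[(2Z,6S,7E)-8-iodo-2,6-dimethylocta-2,7-dien-1-yl]-4-methoxy-3-methylfuran-2(5H)-one | CC1=C(OC)[C@H](C/C(C)=C\CC[C@H](C)/C=C/I)OC1=O | intermediate
23 | dimethyl{(1E)-2-methyl-5-[1-(3-methylbutyl)-5-oxo-2,5-dihydro-1H-pyrrol-3-yl]pent-1-en-1-yl}aluminium | C[Al](C)/C=C(\C)CCCC1=CC(=O)N(CCC(C)C)C1 | intermediate (not isolated)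
24 | chloro{(1E)-2-methyl-5-[1-(3-methylbutyl)-5-oxo-2,5-dihydro-1H-pyrrol-3-yl]pent-1-en-1-yl}zinc | Cl[Zn]/C=C(\C)CCCC1=CC(=O)N(CCC(C)C)C1 | intermediate (not isolated)
25 | (5S)-4-methoxy-3-methyl-5-{(2Z,6S,7E,9E)-2,6,10-trimethyl-13-[1-(3-methylbutyl)-5-oxo-2,5-dihydro-1H-pyrrol-3-yl]trideca-2,7,9-trien-1-yl}furan-2(5H)-one | CC1=C(OC)[C@H](C/C(C)=C\CC[C@H](C)/C=C/C=C(\C)CCCC2=CC(=O)N(CCC(C)C)C2)OC1=O | intermediate
26 | (5S)-4-hydroxy-3-methyl-5-{(2Z,6S,7E,9E)-2,6,10-trimethyl-13-[1-(3-methylbutyl)-5-oxo-2,5-dihydro-1H-pyrrol-3-yl]trideca-2,7,9-trien-1-yl}furan-2(5H)-one | CC1=C(O)[C@H](C/C(C)=C\CC[C@H](C)/C=C/C=C(\C)CCCC2=CC(=O)N(CCC(C)C)C2)OC1=O | target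

**Totals**

Total step count: 14. Longest linear sequence: 11 steps (steps 4–14, from 8).

**Steps most likely to fail**

Step 13. The Lewis-basic lactam may bind the cationic zirconocene and stall the carbometalation, and residual methyl–aluminium may transfer methyl instead of alkenyl in the coupling. Fallback (lactam built after the union), setting out from 1 and 22 and coming back at 25: hept-6-yn-1-ol 1, with its OH carried as the aluminium alkoxide (AlMe3 3.5 equiv, Cp2ZrCl2), is methylaluminated and coupled with 22 under the same ZnCl2/Pd(PPh3)4 conditions to give the hydroxy triene F1. TEMPO/PhI(OAc)2 then gives the aldehyde F2, glyoxylic acid 3 with morpholine·HCl gives the γ-hydroxybutenolide F3, and reductive amination with 5 (NaBH(OAc)3, AcOH) gives 25.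

Step 8. The hindered alkenyl metal may add to the ester carbonyl of 15 instead of opening the epoxide, or the copper-mediated opening may be too slow to outrun loss of alkene geometry on warming. Fallback (enolate alkylation at C2–C3 in place of epoxide opening), setting out from 14 and coming back at 18: the alkenyllithium 16 is trapped with paraformaldehyde to give the allylic alcohol F4, and CBr4/PPh3 gives the allylic bromide F5. The glycolate imide F6 is made from (R)-4-benzyloxazolidin-2-one, n-BuLi and (4-methoxybenzyloxy)acetyl chloride. Its sodium enolate (NaHMDS, THF, −78 → −45 °C) is alkylated by F5 on the face away from the benzyl group to give the alkylated imide F7. NaOMe/MeOH then gives the PMB-protected hydroxy ester F8, and DDQ (CH2Cl2/pH 7 buffer) removes the PMB group to give 18.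

Step 5. The iodo-ylide may scramble to non-iodinated and di-iodinated ylides, lowering the yield, and the Z:E ratio may erode. Fallback (stepwise construction of the trisubstituted haloalkene), setting out from 10 and coming back at 11: CBr4/PPh3 (Ramirez olefination) gives the dibromide F9. Palladium-catalysed trans-selective monomethylation (Me2Zn, Pd(DPEphos)Cl2, THF) replaces the bromine trans to the chain to give the (Z)-bromide F10. Copper-catalysed halogen exchange with retention (CuI, N,N′-dimethylethylenediamine, NaI, dioxane, 110 °C) gives 11.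

**Further compounds**

F1 | step 13 | (5S)-5-[(2Z,6S,7E,9E)-15-hydroxy-2,6,10-trimethylpentadeca-2,7,9-trien-1-yl]-4-methoxy-3-methylfuran-2(5H)-one | CC1=C(OC)[C@H](C/C(C)=C\CC[C@H](C)/C=C/C=C(\C)CCCCCO)OC1=O
F2 | step 13 | (5S)-4-methoxy-3-methyl-5-[(2Z,6S,7E,9E)-2,6,10-trimethyl-15-oxopentadeca-2,7,9-trien-1-yl]furan-2(5H)-one | CC1=C(OC)[C@H](C/C(C)=C\CC[C@H](C)/C=C/C=C(\C)CCCCC=O)OC1=O
F3 | step 13 | (5S)-5-[(2Z,6S,7E,9E)-13-(2-hydroxy-5-oxo-2,5-dihydrofuran-3-yl)-2,6,10-trimethyltrideca-2,7,9-trien-1-yl]-4-methoxy-3-methylfuran-2(5H)-one | CC1=C(OC)[C@H](C/C(C)=C\CC[C@H](C)/C=C/C=C(\C)CCCC2=CC(=O)OC2O)OC1=O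
F4 | step 8 | (2Z,6S,7E)-2,6-dimethyl-8-(trimethylsilyl)octa-2,7-dien-1-ol | OC/C(C)=C\CC[C@H](C)/C=C/[Si](C)(C)C
F5 | step 8 | [(1E,3S,6Z)-8-bromo-3,7-dimethylocta-1,6-dien-1-yl]trimethylsilane | BrC/C(C)=C\CC[C@H](C)/C=C/[Si](C)(C)C
F6 | step 8 | (4R)-4-benzyl-3-{[(4-methoxybenzyl)oxy]acetyl}-1,3-oxazolidin-2-one | COc1ccc(COCC(=O)N2[C@H](Cc3ccccc3)COC2=O)cc1
F7 | step 8 | (4R)-4-benzyl-3-[(2S,4Z,8S,9E)-2-[(4-methoxybenzyl)oxy]-4,8-dimethyl-10-(trimethylsilyl)deca-4,9-dienoyl]-1,3-oxazolidin-2-one | COc1ccc(CO[C@@H](C/C(C)=C\CC[C@H](C)/C=C/[Si](C)(C)C)C(=O)N2[C@H](Cc3ccccc3)COC2=O)cc1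
F8 | step 8 | methyl (2S,4Z,8S,9E)-2-[(4-methoxybenzyl)oxy]-4,8-dimethyl-10-(trimethylsilyl)deca-4,9-dienoate | COC(=O)[C@@H](OCc1ccc(OC)cc1)C/C(C)=C\CC[C@H](C)/C=C/[Si](C)(C)C
F9 | step 5 | (5S)-1,1-dibromo-5-methylhepta-1,6-diene | C=C[C@@H](C)CCC=C(Br)Br
F10 | step 5 | (2Z,6S)-2-bromo-6-methylocta-2,7-diene | C=C[C@@H](C)CC/C=C(/C)Br
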